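**Remark (assumption on the chemistry):** ring atoms are numbered O1, C2 (C=O), C3 (C–CH3), C4, C5; C6 is the exocyclic carbon and C7 the stereocentre. The target is read as the (5E) isomer (chain cis to C4) with (S) configuration at C7.

## Retrosynthetic overview

1. 21 ⇐ (E)-enynyl formate 20: the butenolide is closed last, between the carbonyl carbon C2 and the methyl-bearing C3, by a cycloisomerisation in which a formyl C–H is added trans across a but-2-ynyl C≡C.
2. Enabling feature: in the furan-2(5H)-one ring C2 carries only O1, the carbonyl O and C3, so it can enter as the C–H of a formate ester. C3(CH3)=C4(H) is that C–H added across C3≡C4. The exocyclic C5=C6 is the enol-ester double bond of the formate, so its E geometry is set before the ring exists.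
3. 20 ⇐ ynone 18 (kinetic E-enolate, O-formylation) ⇐ Weinreb amide 16 + propynyl Grignard reagent 17.
4. 16 ⇐ Julia–Kocienski union of sulfone 15 (stereocentre bought with hemiester 10) and enal 9; 9 ⇐ bis-furan bromide 5 (from 1 and 2) by Negishi butenylation and cross-metathesis with methacrolein.
5. Ring order: both furan rings are bought; the butenolide is the only ring made and is formed in the last step.

Key step: step 12

## Route

Step 1
Reactants: 1 3-bromofuran; 2 4-bromofuran-2-carbaldehyde
Product: 4 (4-bromofuran-2-yl)(furan-3-yl)methanol (racemic), via furan-3-yllithium 3 (not isolated)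
Conditions: n-BuLi, THF, −78 °C; then 2, −78 °C; H2O
Reagents that add atoms: none
Why: Bromine–lithium exchange at −78 °C gives the 3-lithiofuran without migration to the 2-position, and its 1,2-addition to the aldehyde is faster than exchange with the ring bromide of 2; the carbinol centre is racemic and is removed in step 2.

Step 2
Reactants: 4 (4-bromofuran-2-yl)(furan-3-yl)methanol
Product: 5 4-bromo-2-(furan-3-ylmethyl)furan
Conditions: Et3SiH, CF3CO2H, CH2Cl2, −20 → 0 °C
Reagents that add atoms: none
Why: Ionic hydrogenation, in which the carbocation stabilised by both furan rings is reduced by hydride transfer from the silane while the C–Br bond stays intact.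

Step 3
Reactants: 5 4-bromo-2-(furan-3-ylmethyl)furan; 6 but-3-en-1-ylzinc bromide
Product: 7 4-(but-3-en-1-yl)-2-(furan-3-ylmethyl)furan
Conditions: Pd(OAc)2 (2 mol %), SPhos (4 mol %), THF, 25–45 °C
Reagents that add atoms: none
Why: Negishi coupling of a primary alkylzinc halide with a heteroaryl bromide, in which the biarylphosphine complex of zerovalent palladium should couple faster than beta-hydride elimination and leave the terminal alkene alone.

Step 4
Reactants: 7 4-(but-3-en-1-yl)-2-(furan-3-ylmethyl)furan; 8 methacrolein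
Product: 9 (2E)-5-[5-(furan-3-ylmethyl)furan-3-yl]-2-methylpent-2-enal
Conditions: second-generation Grubbs catalyst RuCl2(=CHPh)(PCy3)(H2IMes) (5 mol %), excess 8, CH2Cl2, 40 °C
Reagents that add atoms: none
Why: Olefin cross-metathesis of a terminal alkene with excess methacrolein, which should give the trisubstituted enal under thermodynamic control with the chain trans to the formyl group (E), the furan rings being inert.

Step 5
Reactants: 10 (3R)-5-methoxy-3-methyl-5-oxopentanoic acid (methyl hydrogen (R)-3-methylglutarate)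
Product: 12 (4S)-4-methyloxan-2-one, via (3S)-5-hydroxy-3-methylpentanoic acid 11 (not isolated)
Conditions: LiBH4, THF, 0 → 25 °C; then 2 M HCl, 25 °C
Reagents that add atoms: none
Why: LiBH4 reduces the methyl ester but not the lithium carboxylate, and acidification closes the six-membered lactone; the stereocentre is bought with 10 and not touched, and this choice of terminus makes the former acid carbon the future C5.

Step 6
Reactants: 12 (4S)-4-methyloxan-2-one
Product: 13 (3S)-5-hydroxy-N-methoxy-N,3-dimethylpentanamide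
Conditions: MeNH(OMe)·HCl, AlMe3, CH2Cl2, 0 → 25 °C; aqueous Rochelle salt
Reagents that add atoms: N,O-dimethylhydroxylamine hydrochloride, CNOC.Cl
Why: Weinreb aminolysis of a lactone by the aluminium amide formed from AlMe3 and the amine hydrochloride.

Step 7
Reactants: 13 (3S)-5-hydroxy-N-methoxy-N,3-dimethylpentanamide
Product: 14 (3R)-N-methoxy-N,3-dimethyl-5-[(1-phenyl-1H-tetrazol-5-yl)sulfanyl]pentanamide
Conditions: 1-phenyl-1H-tetrazole-5-thiol, PPh3, diisopropyl azodicarboxylate, THF, 0 → 25 °C
Reagents that add atoms: 1-phenyl-1H-tetrazole-5-thiol, Sc1nnnn1-c1ccccc1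
Why: Mitsunobu thioetherification of a primary alcohol with an acidic heteroaryl thiol; the descriptor changes from S to R only because sulfur raises the priority of that branch.

Step 8
Reactants: 14 (3R)-N-methoxy-N,3-dimethyl-5-[(1-phenyl-1H-tetrazol-5-yl)sulfanyl]pentanamide
Product: 15 (3R)-N-methoxy-N,3-dimethyl-5-[(1-phenyl-1H-tetrazol-5-yl)sulfonyl]pentanamide
Conditions: (NH4)6Mo7O24·4H2O (10 mol %), 30 % aqueous H2O2, EtOH, 0 → 25 °C
Reagents that add atoms: hydrogen peroxide, OO
Why: Molybdate-catalysed oxidation of the sulfide to the sulfone, to which the Weinreb amide is inert.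

Step 9
Reactants: 15 (3R)-N-methoxy-N,3-dimethyl-5-[(1-phenyl-1H-tetrazol-5-yl)sulfonyl]pentanamide; 9 (2E)-5-[5-(furan-3-ylmethyl)furan-3-yl]-2-methylpent-2-enal
Product: 16 (3S,5E,7E)-10-[5-(furan-3-ylmethyl)furan-3-yl]-N-methoxy-N,3,7-trimethyldeca-5,7-dienamide
Conditions: KN(SiMe3)2 added last to 15 and 9, 1,2-dimethoxyethane, −78 → 25 °C; aqueous NH4Cl
Reagents that add atoms: none
Why: Julia–Kocienski olefination, in which the phenyltetrazolyl sulfone with a potassium base in an ether solvent should give the E alkene by addition, Smiles rearrangement and anti-elimination, while adding the base last lets the enal trap the sulfonyl carbanion (far more acidic than the amide alpha-position) before it can attack the Weinreb amide.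

Step 10
Reactants: 16 (3S,5E,7E)-10-[5-(furan-3-ylmethyl)furan-3-yl]-N-methoxy-N,3,7-trimethyldeca-5,7-dienamide; 17 prop-1-yn-1-ylmagnesium bromide
Product: 18 (6S,8E,10E)-13-[5-(furan-3-ylmethyl)furan-3-yl]-6,10-dimethyltrideca-8,10-dien-2-yn-4-one
Conditions: THF, 0 °C; poured into cold 1 M HCl
Reagents that add atoms: none
Why: Weinreb ketone synthesis, in which the chelated tetrahedral adduct prevents a second addition and the cold acidic quench removes the released hydroxylamine before it can add to the ynone.

Step 11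
Reactants: 18 (6S,8E,10E)-13-[5-(furan-3-ylmethyl)furan-3-yl]-6,10-dimethyltrideca-8,10-dien-2-yn-4-one
Product: 20 (4E,6S,8E,10E)-13-[5-(furan-3-ylmethyl)furan-3-yl]-6,10-dimethyltrideca-4,8,10-trien-2-yn-4-yl formate, via lithium (4E)-enolate 19 (not isolated)
Conditions: lithium 2,2,6,6-tetramethylpiperidide (from the amine and n-BuLi), THF, −78 °C; then cannulated into acetic formic anhydride (freshly made from sodium formate and acetyl chloride), −78 → −40 °C; pH 7 buffer, fast filtration through Florisil
Reagents that add atoms: acetic formic anhydride, CC(=O)OC=O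
Why: Kinetic deprotonation of the CH2 next to the carbonyl through a closed six-membered transition state should place the chain trans to O–Li because the slim alkynyl group exerts almost no 1,3-strain (as with esters), and the hard mixed anhydride should transfer its formyl group to oxygen with retention, which fixes the E geometry of the later exocyclic alkene.

Step 12
Reactants: 20 (4E,6S,8E,10E)-13-[5-(furan-3-ylmethyl)furan-3-yl]-6,10-dimethyltrideca-4,8,10-trien-2-yn-4-yl formate
Product: 21 (5E)-5-[(2S,4E,6E)-9-[5-(furan-3-ylmethyl)furan-3-yl]-2,6-dimethylnona-4,6-dien-1-ylidene]-3-methylfuran-2(5H)-one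
Conditions: [Rh(dppe)]2(BF4)2 (10 mol %; dppe = Ph2PCH2CH2PPh2), degassed acetone, 25 °C, dark
Reagents that add atoms: none
Why: Proposed new method: the cationic diphosphine complex of monovalent rhodium, held by the alkyne, should insert into the formyl C–H bond of 20 to give an alkoxycarbonyl hydride of trivalent rhodium, add H and Rh trans across the C≡C (H to C4, Rh to C3) to form a six-membered oxarhodacycle, and close the lactone by C–C reductive elimination between C2 and C3. The closest known reaction type is the rhodium-catalysed trans-hydroacylation of 4-alkynals to cyclopent-2-enones with the same catalyst; here the CH2 next to the formyl group is replaced by the enol oxygen, and formyl C–H activation of formate esters is known from catalytic hydroesterification. The one ring formed, the furan-2(5H)-one, closes in a formal 5-endo-dig mode by reductive elimination from the six-membered metallacycle. No stereocentre is created; the E geometry of the exocyclic C5=C6 bond is carried over from the enol formate, which takes no part in the bond changes, and the (S) centre at C7 is remote. The step needs trans addition across the alkyne, which the substrate enforces because only the trans adduct lets C3 reach the acyl carbon through the short O–C5 tether, and it needs C–C bond formation to outrun loss of CO from the alkoxycarbonyl rhodium species, which the chelating alkyne, the base-free medium and the low temperature should favour. The 1,3-diene and the furans are non-chelating ligands and should not divert the catalyst.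

## Compound list

1 | 3-bromofuran | Brc1ccoc1 | starting material
2 | 4-bromofuran-2-carbaldehyde | O=Cc1cc(Br)co1 | starting material
3 | furan-3-yllithium | [Li]c1ccoc1 | intermediate
4 | (4-bromofuran-2-yl)(furan-3-yl)methanol (racemic) | OC(c1ccoc1)c1cc(Br)co1 | intermediate
5 | 4-bromo-2-(furan-3-ylmethyl)furan | Brc1coc(Cc2ccoc2)c1 | intermediate
6 | but-3-en-1-ylzinc bromide | C=CCC[Zn]Br | starting material
7 | 4-(but-3-en-1-yl)-2-(furan-3-ylmethyl)furan | C=CCCc1coc(Cc2ccoc2)c1 | intermediate
8 | methacrolein (2-methylprop-2-enal) | CC(=C)C=O | starting material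
9 | (2E)-5-[5-(furan-3-ylmethyl)furan-3-yl]-2-methylpent-2-enal | O=C/C(C)=C/CCc1coc(Cc2ccoc2)c1 | intermediate
10 | (3R)-5-methoxy-3-methyl-5-oxopentanoic acid | OC(=O)C[C@@H](C)CC(=O)OC | starting material
11 | (3S)-5-hydroxy-3-methylpentanoic acid | OC(=O)C[C@@H](C)CCO | intermediate
12 | (4S)-4-methyloxan-2-one | O=C1C[C@@H](C)CCO1 | intermediate
13 | (3S)-5-hydroxy-N-methoxy-N,3-dimethylpentanamide | CON(C)C(=O)C[C@@H](C)CCO | intermediate
14 | (3R)-N-methoxy-N,3-dimethyl-5-[(1-phenyl-1H-tetrazol-5-yl)sulfanyl]pentanamide | CON(C)C(=O)C[C@@H](C)CCSc1nnnn1-c1ccccc1 | intermediate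
15 | (3R)-N-methoxy-N,3-dimethyl-5-[(1-phenyl-1H-tetrazol-5-yl)sulfonyl]pentanamide | CON(C)C(=O)C[C@@H](C)CCS(=O)(=O)c1nnnn1-c1ccccc1 | intermediate
16 | (3S,5E,7E)-10-[5-(furan-3-ylmethyl)furan-3-yl]-N-methoxy-N,3,7-trimethyldeca-5,7-dienamide | CON(C)C(=O)C[C@@H](C)C/C=C/C(C)=C/CCc1coc(Cc2ccoc2)c1 | intermediate
17 | prop-1-yn-1-ylmagnesium bromide | CC#C[Mg]Br | starting material
18 | (6S,8E,10E)-13-[5-(furan-3-ylmethyl)furan-3-yl]-6,10-dimethyltrideca-8,10-dien-2-yn-4-one | CC#CC(=O)C[C@@H](C)C/C=C/C(C)=C/CCc1coc(Cc2ccoc2)c1 | intermediate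
19 | lithium (4E,6S,8E,10E)-13-[5-(furan-3-ylmethyl)furan-3-yl]-6,10-dimethyltrideca-4,8,10-trien-2-yn-4-olate | CC#C/C(O[Li])=C\[C@@H](C)C/C=C/C(C)=C/CCc1coc(Cc2ccoc2)c1 | intermediate
20 | (4E,6S,8E,10E)-13-[5-(furan-3-ylmethyl)furan-3-yl]-6,10-dimethyltrideca-4,8,10-trien-2-yn-4-yl formate | CC#C/C(OC=O)=C\[C@@H](C)C/C=C/C(C)=C/CCc1coc(Cc2ccoc2)c1 | intermediate
21 | (5E)-5-[(2S,4E,6E)-9-[5-(furan-3-ylmethyl)furan-3-yl]-2,6-dimethylnona-4,6-dien-1-ylidene]-3-methylfuran-2(5H)-one | CC1=C/C(=C\[C@@H](C)C/C=C/C(C)=C/CCc2coc(Cc3ccoc3)c2)OC1=O | target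

## Count and risks

Total step count: 12. Longest linear sequence: 8 steps (10 → 21 through steps 5–12; the branch from 1 and 2 through steps 1–4 and 9–12 is equally long).

**Step 12 (bears the label).** What may go wrong: loss of CO from the alkoxycarbonyl rhodium hydride, which returns ynone 18 and leaves an inactive rhodium carbonyl, or hydride addition that never reaches the trans adduct so that the alkyne oligomerises. The fallback uses known chemistry (vinylogous Mukaiyama aldol addition, then stereospecific anti-elimination; the lactone ring is then bought, not closed). It sets out from enal 9 and comes back to the route at 21.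

Takai iodo-olefination of 9 (CrCl2, CHI3, THF, 0 °C) should give the dienyl iodide 2-(furan-3-ylmethyl)-4-[(3E,5E)-6-iodo-4-methylhexa-3,5-dien-1-yl]furan F1. Commercial (2R)-3-bromo-2-methylpropan-1-ol is silylated (t-BuMe2SiCl, imidazole) to [(2R)-3-bromo-2-methylpropoxy](tert-butyl)dimethylsilane F2. Zinc dust (I2 cat., N,N-dimethylacetamide, 70 °C) turns it into {(2R)-3-[(tert-butyldimethylsilyl)oxy]-2-methylpropyl}zinc bromide F3. Negishi coupling of this with F1 (Pd(PPh3)4, THF) gives the silyl ether tert-butyl{[(2S,4E,6E)-9-[5-(furan-3-ylmethyl)furan-3-yl]-2,6-dimethylnona-4,6-dien-1-yl]oxy}dimethylsilane F4. Bu4NF then gives the alcohol (2S,4E,6E)-9-[5-(furan-3-ylmethyl)furan-3-yl]-2,6-dimethylnona-4,6-dien-1-ol F5, and Dess–Martin periodinane the aldehyde (2S,4E,6E)-9-[5-(furan-3-ylmethyl)furan-3-yl]-2,6-dimethylnona-4,6-dienal F6, which already holds the (S) centre next to the future C6.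

The silyl dienol ether tert-butyldimethyl[(3-methylfuran-2-yl)oxy]silane F7 (from commercial 3-methylfuran-2(5H)-one, t-BuMe2SiOSO2CF3, Et3N) is added to F6 with BF3·OEt2 at −78 °C. From the mixture of adducts the 5,6-anti isomer (5S)-5-[(1R,2S,4E,6E)-9-[5-(furan-3-ylmethyl)furan-3-yl]-1-hydroxy-2,6-dimethylnona-4,6-dien-1-yl]-3-methylfuran-2(5H)-one F8 is separated. With (CF3SO2)2O and pyridine it is converted into the triflate (1R,2S,4E,6E)-9-[5-(furan-3-ylmethyl)furan-3-yl]-2,6-dimethyl-1-[(2S)-4-methyl-5-oxo-2,5-dihydrofuran-2-yl]nona-4,6-dien-1-yl trifluoromethanesulfonate F9. This should lose triflic acid by anti-elimination; with H at C5 and the triflate anti-periplanar the chain lies cis to C4, which gives 21.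

**Step 11.** What may go wrong: enolisation with too little preference for the E enolate, C-formylation in place of O-formylation, or hydrolysis of 20 on isolation. The fallback fixes and purifies the enolate geometry at the stage of an isolable silyl enol ether and then acylates an amine-free enolate. It sets out from 18 and comes back at 19.

Lithium 2,2,6,6-tetramethylpiperidide is added to 18 in the presence of Me3SiCl (internal quench, THF, −78 °C) to give the silyl enol ether trimethyl{[(4E,6S,8E,10E)-13-[5-(furan-3-ylmethyl)furan-3-yl]-6,10-dimethyltrideca-4,8,10-trien-2-yn-4-yl]oxy}silane F10. Its E isomer is purified, and MeLi (THF, 0 °C) regenerates 19 with retention of geometry; 19 is then O-formylated as in step 11.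

**Step 9.** What may go wrong: attack of the sulfonyl carbanion on the Weinreb amide five atoms away, deprotonation of the enal at its gamma position, or loss of E selectivity. The fallback reverses the roles of the partners in an E-selective Wittig reaction of an allylic tributylphosphonium ylide. It sets out from 13 and 9 and comes back at 16.

Dess–Martin oxidation of 13 gives the aldehyde (3S)-N-methoxy-N,3-dimethyl-5-oxopentanamide F11. Enal 9 is reduced (NaBH4, CeCl3·7H2O, MeOH) to the allylic alcohol (2E)-5-[5-(furan-3-ylmethyl)furan-3-yl]-2-methylpent-2-en-1-ol F12. CBr4 and PPh3 convert it into the allylic bromide 4-[(3E)-5-bromo-4-methylpent-3-en-1-yl]-2-(furan-3-ylmethyl)furan F13, and PBu3 quaternises this to the phosphonium salt tributyl{(2E)-5-[5-(furan-3-ylmethyl)furan-3-yl]-2-methylpent-2-en-1-yl}phosphonium bromide F14. LiN(SiMe3)2 (THF, −78 °C) gives the ylide tributyl{(2E)-5-[5-(furan-3-ylmethyl)furan-3-yl]-2-methylpent-2-en-1-ylidene}phosphorane F15, which with F11 should give 16.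

## Further compounds

F1 | step 12 | 2-(furan-3-ylmethyl)-4-[(3E,5E)-6-iodo-4-methylhexa-3,5-dien-1-yl]furan | I/C=C/C(C)=C/CCc1coc(Cc2ccoc2)c1
F2 | step 12 | [(2R)-3-bromo-2-methylpropoxy](tert-butyl)dimethylsilane | CC(C)(C)[Si](C)(C)OC[C@@H](C)CBr
F3 | step 12 | {(2R)-3-[(tert-butyldimethylsilyl)oxy]-2-methylpropyl}zinc bromide | CC(C)(C)[Si](C)(C)OC[C@@H](C)C[Zn]Br
F4 | step 12 | tert-butyl{[(2S,4E,6E)-9-[5-(furan-3-ylmethyl)furan-3-yl]-2,6-dimethylnona-4,6-dien-1-yl]oxy}dimethylsilane | CC(C)(C)[Si](C)(C)OC[C@@H](C)C/C=C/C(C)=C/CCc1coc(Cc2ccoc2)c1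
F5 | step 12 | (2S,4E,6E)-9-[5-(furan-3-ylmethyl)furan-3-yl]-2,6-dimethylnona-4,6-dien-1-ol | OC[C@@H](C)C/C=C/C(C)=C/CCc1coc(Cc2ccoc2)c1
F6 | step 12 | (2S,4E,6E)-9-[5-(furan-3-ylmethyl)furan-3-yl]-2,6-dimethylnona-4,6-dienal | O=C[C@@H](C)C/C=C/C(C)=C/CCc1coc(Cc2ccoc2)c1
F7 | step 12 | tert-butyldimethyl[(3-methylfuran-2-yl)oxy]silane | Cc1ccoc1O[Si](C)(C)C(C)(C)C
F8 | step 12 | (5S)-5-[(1R,2S,4E,6E)-9-[5-(furan-3-ylmethyl)furan-3-yl]-1-hydroxy-2,6-dimethylnona-4,6-dien-1-yl]-3-methylfuran-2(5H)-one | CC1=C[C@H](OC1=O)[C@H](O)[C@@H](C)C/C=C/C(C)=C/CCc2coc(Cc3ccoc3)c2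
F9 | step 12 | (1R,2S,4E,6E)-9-[5-(furan-3-ylmethyl)furan-3-yl]-2,6-dimethyl-1-[(2S)-4-methyl-5-oxo-2,5-dihydrofuran-2-yl]nona-4,6-dien-1-yl trifluoromethanesulfonate | CC1=C[C@H](OC1=O)[C@H](OS(=O)(=O)C(F)(F)F)[C@@H](C)C/C=C/C(C)=C/CCc2coc(Cc3ccoc3)c2
F10 | step 11 | trimethyl{[(4E,6S,8E,10E)-13-[5-(furan-3-ylmethyl)furan-3-yl]-6,10-dimethyltrideca-4,8,10-trien-2-yn-4-yl]oxy}silane | CC#C/C(O[Si](C)(C)C)=C\[C@@H](C)C/C=C/C(C)=C/CCc1coc(Cc2ccoc2)c1
F11 | step 9 | (3S)-N-methoxy-N,3-dimethyl-5-oxopentanamide | CON(C)C(=O)C[C@@H](C)CC=O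
F12 | step 9 | (2E)-5-[5-(furan-3-ylmethyl)furan-3-yl]-2-methylpent-2-en-1-ol | OC/C(C)=C/CCc1coc(Cc2ccoc2)c1
F13 | step 9 | 4-[(3E)-5-bromo-4-methylpent-3-en-1-yl]-2-(furan-3-ylmethyl)furan | BrC/C(C)=C/CCc1coc(Cc2ccoc2)c1
F14 | step 9 | tributyl{(2E)-5-[5-(furan-3-ylmethyl)furan-3-yl]-2-methylpent-2-en-1-yl}phosphonium bromide | CCCC[P+](CCCC)(CCCC)C/C(C)=C/CCc1coc(Cc2ccoc2)c1.[Br-]
F15 | step 9 | tributyl{(2E)-5-[5-(furan-3-ylmethyl)furan-3-yl]-2-methylpent-2-en-1-ylidene}phosphorane | CCCCP(CCCC)(CCCC)=C/C(C)=C/CCc1coc(Cc2ccoc2)c1
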